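## Retrosynthetic overview

1. The target is a cis-fused hydrindane (ring A cyclohexene, ring B cyclopentane) whose C1 and C6 are bridged by a seven-carbon chain, closing the eleven-membered ring C. The enabling feature is the allylic acetate unit C(=CH2)–CH(OAc) of ring C: the methylene-bearing carbon sits on ring B and maps onto the internal carbon of a terminal alkyne, the oxygenated carbon maps onto an aldehyde at the chain end, and the cis fusion holds the alkyne on the concave face under ring A, beside the chain.
2. Ring C is closed last (only protecting-group work follows) by a nickel-catalysed, exo-selective reductive ynal macrocyclization that also creates the exocyclic methylene and the oxygenated stereocentre.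
3. Before that, the chain is joined to ring A by B-alkyl Suzuki coupling at an enol triflate (tetrasubstituted alkene). The trans-diol comes from a convex-face enone epoxide opened with inversion at its allylic carbon, and the alkyne from convex-face hydroboration of a C1 methylene followed by one-carbon homologation.
4. Rings A and B: Robinson annulation gives ring A as a 4,4-disubstituted cyclohexadienone; an asymmetric intramolecular Stetter reaction desymmetrizes it, closing ring B and setting the quaternary methyl centre and the cis fusion.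
5. The chain stereocentre comes from a copper-catalysed asymmetric allylic alkylation. Ring order: A, then B, then C.

Key step: step 19

Remarks on the chemistry:
- Locants in names follow indene numbering for the bicycle (C1–C3, C3a, C4–C7, C7a); C3a carries the angular methyl, C6 the side chain, C1 the future alkyne. β is the face of the C3a methyl group. Chain carbons C1′–C6′ are counted from C6.
- Where a chiral catalyst is named without descriptor (triazolium salt, Taniaphos, DP-IPr), the antipode that delivers the drawn configuration is meant.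
- Compound 9 is expected as a C7 epimer mixture (7β drawn); both epimers converge in step 8.
- Compounds 1, 2, 13, 15 and all reagents are taken as commercial.

## Route

Step 1
Reactants: 1 2-methylpent-4-enal (racemic), 2 methyl vinyl ketone
Product: 3 4-allyl-4-methylcyclohex-2-en-1-one (racemic)
Conditions: KOH (cat.), MeOH, 0 °C then 65 °C
Reagents that add atoms: none
Why: Robinson annulation (Michael addition of the α-branched aldehyde enolate to the enone, then aldol condensation) is the standard entry to 4,4-disubstituted cyclohexenones; the quaternary carbon is racemic here and becomes prochiral in step 2.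

Step 2
Reactants: 3 4-allyl-4-methylcyclohex-2-en-1-one
Product: 4 4-allyl-4-methylcyclohexa-2,5-dien-1-one
Conditions: DDQ, 1,4-dioxane, 100 °C
Reagents that add atoms: none
Why: DDQ dehydrogenation of a 4,4-disubstituted cyclohexenone to the cross-conjugated dienone is routine; the quaternary C4 blocks aromatization and the product is achiral.

Step 3
Reactants: 4 4-allyl-4-methylcyclohexa-2,5-dien-1-one
Product: 5 3-(1-methyl-4-oxocyclohexa-2,5-dien-1-yl)propanal
Conditions: PdCl2(PhCN)2 (cat.), CuCl2·2H2O (cat.), AgNO2 (cat.), O2 (1 atm), t-BuOH/MeNO2 15:1, rt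
Reagents that add atoms: dioxygen, O=O
Why: The nitrite-modified Wacker oxidation delivers oxygen to the terminal carbon of an unbiased monosubstituted alkene (aldehyde-selective, anti-Markovnikov), while the internal, electron-poor dienone alkenes should not react.

Step 4
Reactants: 5 3-(1-methyl-4-oxocyclohexa-2,5-dien-1-yl)propanal
Product: 6 (3aR,7aS)-3a-methyl-2,3,3a,7a-tetrahydro-1H-indene-1,6(7H)-dione
Conditions: aminoindanol-derived N-pentafluorophenyl triazolium tetrafluoroborate (10 mol%), KHMDS (10 mol%), toluene, rt
Reagents that add atoms: none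
Why: Asymmetric intramolecular Stetter reaction: the carbene–aldehyde adduct (acyl anion equivalent) adds 5-exo to one of the two enantiotopic enone units, closing ring B and setting the quaternary C3a and C7a in one event (cis fusion enforced by the three-atom tether, absolute sense by the chiral triazolylidene), as known for the desymmetrization of 4,4-disubstituted cyclohexadienones.

Step 5
Reactants: 6 (3aR,7aS)-3a-methyl-2,3,3a,7a-tetrahydro-1H-indene-1,6(7H)-dione
Product: 7 cis-3a-methyl-1-methylidene-1,2,3,3a,7,7a-hexahydro-6H-inden-6-one (3a-methyl and 7a-H both β)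
Conditions: Ph3PCH3Br, KOt-Bu, THF, 0 °C
Reagents that add atoms: methyltriphenylphosphonium bromide, C[P+](c1ccccc1)(c1ccccc1)c1ccccc1.[Br-]
Why: Wittig methylenation is chemoselective for the saturated, more electrophilic cyclopentanone over the conjugated enone carbonyl, as is usual for saturated ketone/enone pairs.

Step 6
Reactants: 7 cis-3a-methyl-1-methylidene-1,2,3,3a,7,7a-hexahydro-6H-inden-6-one
Product: 9 7-methyl enone (cis-3a,7-dimethyl-1-methylidene-1,2,3,3a,7,7a-hexahydro-6H-inden-6-one; 7β-methyl drawn), via lithium dienolate 8 (not isolated)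
Conditions: LDA, THF, −78 °C; then MeI, −78 to 0 °C
Reagents that add atoms: iodomethane, CI
Why: Kinetic α′-deprotonation of the enone (C7 is its only enolizable position) and C-methylation of the cross-conjugated dienolate (enolate alkylation); the new C7 centre, expected mainly β by convex-face attack, is erased in step 8.

Step 7
Reactants: 9 7-methyl enone
Product: 10 4β,5β-epoxy ketone (4β,5β-epoxy-3a,7-dimethyl-1-methylidene-octahydro-6H-inden-6-one)
Conditions: H2O2 (30% aq.), NaOH (cat.), MeOH, 0 °C
Reagents that add atoms: hydrogen peroxide, OO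
Why: Weitz–Scheffer nucleophilic epoxidation: hydroperoxide should add to C4 from the convex β face, anti to the pseudoaxial C3 methylene of ring B, so the oxirane oxygen (the later C4 hydroxyl) is cis to the angular methyl; this sets C4 and C5.

Step 8
Reactants: 10 4β,5β-epoxy ketone
Product: 12 enol triflate (4β,5β-epoxy-3a,7-dimethyl-1-methylidene-2,3,3a,4,5,7a-hexahydro-1H-inden-6-yl trifluoromethanesulfonate), via potassium enolate 11 (not isolated)
Conditions: KHMDS, THF, −78 °C; then PhNTf2, −78 to 0 °C
Reagents that add atoms: N-phenylbis(trifluoromethanesulfonimide), O=S(=O)(N(c1ccccc1)S(=O)(=O)C(F)(F)F)C(F)(F)F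
Why: Enolization can only go toward C7 because C5 is an oxirane carbon, and O-sulfonylation of the enolate (enol triflate formation) gives the tetrasubstituted enol triflate regiospecifically while deleting the C7 stereocentre.

Step 9
Reactants: 13 (E)-1,4-dibromobut-2-ene
Product: 14 (E)-1-bromo-4-[(4-methoxybenzyl)oxy]but-2-ene
Conditions: 4-methoxybenzyl alcohol, NaH, THF, 0 °C (13 in threefold excess)
Reagents that add atoms: 4-methoxybenzyl alcohol, COc1ccc(CO)cc1
Why: Williamson ether synthesis; the excess of the symmetric dibromide favours mono-substitution and the E alkene is untouched.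

Step 10
Reactants: 15 (3-bromopropoxy)(tert-butyl)dimethylsilane, 14 (E)-1-bromo-4-[(4-methoxybenzyl)oxy]but-2-ene
Product: 17 (S)-tert-butyl{[4-({(4-methoxybenzyl)oxy}methyl)hex-5-en-1-yl]oxy}dimethylsilane, via Grignard reagent 16 (not isolated)
Conditions: Mg, Et2O, rt; then 14, CuBr·SMe2 (3 mol%), Taniaphos (3.3 mol%), CH2Cl2, −78 °C
Reagents that add atoms: none
Why: Copper-catalysed asymmetric allylic alkylation (SN2′) of the E allylic bromide by the alkyl Grignard reagent gives the branched terminal alkene; the ferrocenyl diphosphine on copper sets the stereocentre (the future C3′), as known for 4-alkoxybut-2-enyl bromides.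

Step 11
Reactants: 17 (S)-chain alkene, 12 enol triflate
Product: 19 vinyl epoxide (core of 12 carrying at C6 the (3′R)-6′-(tert-butyldimethylsilyloxy)-3′-[(4-methoxybenzyloxy)methyl]hexyl chain), via B-alkyl-9-BBN 18 (not isolated)
Conditions: 9-BBN, THF, rt; then 12, Pd(dppf)Cl2 (5 mol%), AsPh3 (10 mol%), Cs2CO3, DMF/THF/H2O, rt
Reagents that add atoms: none
Why: B-alkyl Suzuki–Miyaura coupling: anti-Markovnikov hydroboration of the vinyl group and palladium-catalysed sp3–sp2 coupling with the enol triflate form the C6–C1′ bond and fix the tetrasubstituted ring-A alkene; hydroboration is completed before 12 is added so that its methylidene group stays intact.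

Step 12
Reactants: 19 vinyl epoxide
Product: 20 4β,5α-diol (trans-diol; C6=C7 alkene, C1 methylidene, chain as in 19)
Conditions: HClO4 (2 mol%), THF/H2O 3:1, 0 °C
Reagents that add atoms: water, O
Why: Acid-catalysed hydrolysis of the vinyl epoxide: water attacks the allylic, cation-stabilized C5 anti to the oxirane (inversion) while neopentyl C4 keeps its β oxygen, which should give the 4β,5α trans-diol.

Step 13
Reactants: 20 4β,5α-diol
Product: 21 4β,5α-bis(tert-butyldimethylsilyl) ether
Conditions: TBSOTf, 2,6-lutidine, CH2Cl2, 0 °C to rt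
Reagents that add atoms: tert-butyldimethylsilyl trifluoromethanesulfonate, CC(C)(C)[Si](C)(C)OS(=O)(=O)C(F)(F)F
Why: A silyl triflate with a hindered base silylates both secondary alcohols, including the neopentyl C4 hydroxyl (silyl ether formation).

Step 14
Reactants: 21 bis-TBS ether
Product: 23 1α-hydroxymethyl compound (H1 β), via B-alkyl-9-BBN adduct 22 (not isolated)
Conditions: 9-BBN, THF, 40 °C; then NaOH, H2O2, 0 °C to rt
Reagents that add atoms: hydrogen peroxide, OO
Why: Hydroboration–oxidation: 9-BBN adds only to the 1,1-disubstituted exocyclic alkene (the tetrasubstituted alkene is inert) and from the convex β face, placing hydrogen β and the CH2–B group α at C1, so the hydroxymethyl group ends on the concave face as the target requires (sets C1).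

Step 15
Reactants: 23 1α-hydroxymethyl compound
Product: 24 1α-carbaldehyde
Conditions: Dess–Martin periodinane, NaHCO3, CH2Cl2, 0 °C
Reagents that add atoms: none
Why: Buffered Dess–Martin oxidation gives the aldehyde under non-basic conditions, so the thermodynamically less favoured concave-face aldehyde should not epimerize; it is used at once.

Step 16
Reactants: 24 1α-carbaldehyde
Product: 25 1α-ethynyl compound (terminal alkyne)
Conditions: TMSCHN2, n-BuLi, THF, −78 °C then 0 °C
Reagents that add atoms: (trimethylsilyl)diazomethane, C[Si](C)(C)C=[N+]=[N-]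
Why: Colvin homologation: lithiated (trimethylsilyl)diazomethane adds to the aldehyde at −78 °C, Peterson-type loss of lithium trimethylsilanolate and of N2 gives an alkylidene carbene, and 1,2-hydrogen shift gives the terminal alkyne faster than the α-centre can epimerize.

Step 17
Reactants: 25 1α-ethynyl compound
Product: 26 primary alcohol (C6′–OH)
Conditions: HF·pyridine, pyridine, THF, 0 °C
Reagents that add atoms: none
Why: Buffered HF·pyridine cleaves the unhindered primary TBS ether much faster than the two hindered secondary ones (selective desilylation).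

Step 18
Reactants: 26 primary alcohol
Product: 27 ynal (C6′ aldehyde, 1α-ethynyl)
Conditions: Dess–Martin periodinane, NaHCO3, CH2Cl2, 0 °C to rt
Reagents that add atoms: none
Why: Dess–Martin oxidation of the primary alcohol; the alkyne, the PMB ether and the silyl ethers are inert.

Step 19
Reactants: 27 ynal
Product: 28 macrocyclic triethylsilyl ether (ring C closed between C6′ and the alkene carbon on C1; exocyclic methylene; (6′S)-OSiEt3)
Conditions: Ni(cod)2 (30 mol%), DP-IPr·HBF4 [1,3-bis(2,6-diisopropylphenyl)-4,5-diphenylimidazolinium tetrafluoroborate] (30 mol%), KOt-Bu (30 mol%), Et3SiH (5 equiv), THF, rt to 50 °C, syringe-pump addition of 27 (final 2 mM)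
Reagents that add atoms: triethylsilane, CC[SiH](CC)CC
Why: Zerovalent nickel bearing the bulky N-heterocyclic carbene binds the alkyne and the aldehyde of 27 and couples them oxidatively to an oxanickelacyclopentene in which the new C–C bond joins the internal alkyne carbon to the aldehyde carbon; σ-bond metathesis of the Ni–O bond with Et3SiH and C–H reductive elimination then release the 1,1-disubstituted alkene and the silyl ether and return the catalyst. The closest known reaction type is the carbene–nickel-catalysed reductive macrocyclization of terminal ynals with trialkylsilanes, which with a bulky carbene gives eleven-membered rings carrying an exocyclic methylene next to a silyloxy carbon. Ring C (eleven-membered) is closed in the exo mode, by bonding at the internal alkyne carbon; the endo mode would give a twelve-membered (E)-cycloalkene. The single new stereocentre C6′ is set in the oxidative cyclization by the conformation of the tethered metallacycle: the cis-hydrindane fixes the alkyne on the concave α face below ring A and the chain leaves from sp2 C6, so only a few low-strain approach geometries exist, and the one with the C3′ substituent pseudo-equatorial is expected to lead to the (S) centre, reinforced by choosing the matched antipode of the C2-symmetric carbene. The step needs exo over endo regioselectivity, secured by the steric demand of the carbene (nickel goes to the unsubstituted alkyne terminus) and by the strain of an (E)-alkene in a twelve-membered ring bridged across the bicycle. It also needs cyclization to outrun oligomerization and simple hydrosilylation, secured by slow addition to high dilution.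

Step 20
Reactants: 28 macrocyclic triethylsilyl ether
Product: 29 primary alcohol (3′-CH2OH; TES and TBS ethers kept)
Conditions: DDQ, CH2Cl2/pH 7 buffer, 0 °C
Reagents that add atoms: none
Why: Oxidative PMB cleavage with DDQ (hydride abstraction from the electron-rich benzyl ether, then hydrolysis); the C6′ oxygen stays protected as its TES ether, which keeps the allylic position safe from oxidation.

Step 21
Reactants: 29 primary alcohol
Product: 30 diol ((6′S)-OH and 3′-CH2OH; 4β,5α-bis-TBS ether)
Conditions: PPTS, MeOH/CH2Cl2, 0 °C to rt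
Reagents that add atoms: none
Why: Mild acid methanolysis removes the secondary TES ether selectively while the two hindered TBS ethers stay (selective desilylation).

Step 22
Reactants: 30 diol
Product: 31 diacetate bis-TBS ether
Conditions: Ac2O, pyridine, DMAP (cat.), CH2Cl2, rt
Reagents that add atoms: acetic anhydride, CC(=O)OC(C)=O
Why: DMAP-catalysed acylation esterifies the primary and the secondary allylic alcohol with retention at C6′.

Step 23
Reactants: 31 diacetate bis-TBS ether
Product: 32 target CNP0193272.1
Conditions: HF·pyridine, pyridine, THF, rt to 40 °C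
Reagents that add atoms: none
Why: Fluoride-mediated cleavage of both TBS ethers with buffered HF·pyridine, under which the acetates and the allylic system should be stable, liberates the trans-diol and gives the target.

## Compound list

1 | 2-methylpent-4-enal (racemic) | C=CCC(C)C=O | starting material
2 | methyl vinyl ketone | C=CC(C)=O | starting material
3 | 4-allyl-4-methylcyclohex-2-en-1-one (racemic) | C=CCC1(C)CCC(=O)C=C1 | intermediate
4 | 4-allyl-4-methylcyclohexa-2,5-dien-1-one | C=CCC1(C)C=CC(=O)C=C1 | intermediate
5 | 3-(1-methyl-4-oxocyclohexa-2,5-dien-1-yl)propanal | O=CCCC1(C)C=CC(=O)C=C1 | intermediate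
6 | (3aR,7aS)-3a-methyl-2,3,3a,7a-tetrahydro-1H-indene-1,6(7H)-dione | O=C1C[C@@H]2C(=O)CC[C@]2(C)C=C1 | intermediate
7 | cis-3a-methyl-1-methylidene-1,2,3,3a,7,7a-hexahydro-6H-inden-6-one | O=C1C[C@@H]2C(=C)CC[C@]2(C)C=C1 | intermediate
8 | lithium dienolate of 7 | [Li]OC1=C[C@@H]2C(=C)CC[C@]2(C)C=C1 | intermediate
9 | 7-methyl enone (7β-methyl drawn) | O=C1[C@@H](C)[C@@H]2C(=C)CC[C@]2(C)C=C1 | intermediate
10 | 4β,5β-epoxy ketone | O=C1[C@@H](C)[C@@H]2C(=C)CC[C@]2(C)[C@@H]3[C@H]1O3 | intermediate
11 | potassium enolate of 10 | [K]OC1=C(C)[C@@H]2C(=C)CC[C@]2(C)[C@@H]3[C@H]1O3 | intermediate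
12 | enol triflate of 10 (C6–OTf, C6=C7) | O=S(=O)(OC1=C(C)[C@@H]2C(=C)CC[C@]2(C)[C@@H]3[C@H]1O3)C(F)(F)F | intermediate
13 | (E)-1,4-dibromobut-2-ene | BrC/C=C/CBr | starting material
14 | (E)-1-bromo-4-[(4-methoxybenzyl)oxy]but-2-ene | BrC/C=C/COCc1ccc(OC)cc1 | intermediate
15 | (3-bromopropoxy)(tert-butyl)dimethylsilane | CC(C)(C)[Si](C)(C)OCCCBr | starting material
16 | 3-(tert-butyldimethylsilyloxy)propylmagnesium bromide | CC(C)(C)[Si](C)(C)OCCC[Mg]Br | intermediate
17 | (S)-tert-butyl{[4-({(4-methoxybenzyl)oxy}methyl)hex-5-en-1-yl]oxy}dimethylsilane | CC(C)(C)[Si](C)(C)OCCC[C@H](COCc1ccc(OC)cc1)C=C | intermediate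
18 | B-alkyl-9-BBN from 17 (boron on the terminal carbon; R) | CC(C)(C)[Si](C)(C)OCCC[C@H](COCc1ccc(OC)cc1)CCB1C2CCCC1CCC2 | intermediate
19 | vinyl epoxide (4β,5β-epoxide; (3′R) chain on C6) | CC(C)(C)[Si](C)(C)OCCC[C@H](COCc1ccc(OC)cc1)CCC2=C(C)[C@@H]3C(=C)CC[C@]3(C)[C@@H]4[C@H]2O4 | intermediate
20 | 4β,5α-diol | CC(C)(C)[Si](C)(C)OCCC[C@H](COCc1ccc(OC)cc1)CCC2=C(C)[C@@H]3C(=C)CC[C@]3(C)[C@@H](O)[C@@H]2O | intermediate
21 | 4β,5α-bis-TBS ether | CC(C)(C)[Si](C)(C)OCCC[C@H](COCc1ccc(OC)cc1)CCC2=C(C)[C@@H]3C(=C)CC[C@]3(C)[C@@H](O[Si](C)(C)C(C)(C)C)[C@@H]2O[Si](C)(C)C(C)(C)C | intermediate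
22 | B-alkyl-9-BBN adduct at the C1 methylene (CH2–B α) | CC(C)(C)[Si](C)(C)OCCC[C@H](COCc1ccc(OC)cc1)CCC2=C(C)[C@@H]3[C@H](CB4C5CCCC4CCC5)CC[C@]3(C)[C@@H](O[Si](C)(C)C(C)(C)C)[C@@H]2O[Si](C)(C)C(C)(C)C | intermediate
23 | 1α-hydroxymethyl compound | CC(C)(C)[Si](C)(C)OCCC[C@H](COCc1ccc(OC)cc1)CCC2=C(C)[C@@H]3[C@H](CO)CC[C@]3(C)[C@@H](O[Si](C)(C)C(C)(C)C)[C@@H]2O[Si](C)(C)C(C)(C)C | intermediate
24 | 1α-carbaldehyde | CC(C)(C)[Si](C)(C)OCCC[C@H](COCc1ccc(OC)cc1)CCC2=C(C)[C@@H]3[C@H](C=O)CC[C@]3(C)[C@@H](O[Si](C)(C)C(C)(C)C)[C@@H]2O[Si](C)(C)C(C)(C)C | intermediate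
25 | 1α-ethynyl compound | CC(C)(C)[Si](C)(C)OCCC[C@H](COCc1ccc(OC)cc1)CCC2=C(C)[C@@H]3[C@H](C#C)CC[C@]3(C)[C@@H](O[Si](C)(C)C(C)(C)C)[C@@H]2O[Si](C)(C)C(C)(C)C | intermediate
26 | primary alcohol (C6′–OH) | OCCC[C@H](COCc1ccc(OC)cc1)CCC2=C(C)[C@@H]3[C@H](C#C)CC[C@]3(C)[C@@H](O[Si](C)(C)C(C)(C)C)[C@@H]2O[Si](C)(C)C(C)(C)C | intermediate
27 | ynal | O=CCC[C@H](COCc1ccc(OC)cc1)CCC2=C(C)[C@@H]3[C@H](C#C)CC[C@]3(C)[C@@H](O[Si](C)(C)C(C)(C)C)[C@@H]2O[Si](C)(C)C(C)(C)C | intermediate
28 | macrocyclic triethylsilyl ether ((6′S); PMB ether; bis-TBS) | C=C1[C@@H](O[Si](CC)(CC)CC)CC[C@H](COCc4ccc(OC)cc4)CCC2=C(C)[C@@H]3[C@H]1CC[C@]3(C)[C@@H](O[Si](C)(C)C(C)(C)C)[C@@H]2O[Si](C)(C)C(C)(C)C | intermediate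
29 | macrocyclic primary alcohol (TES and bis-TBS kept) | C=C1[C@@H](O[Si](CC)(CC)CC)CC[C@H](CO)CCC2=C(C)[C@@H]3[C@H]1CC[C@]3(C)[C@@H](O[Si](C)(C)C(C)(C)C)[C@@H]2O[Si](C)(C)C(C)(C)C | intermediate
30 | macrocyclic diol ((6′S)-OH and 3′-CH2OH; bis-TBS) | C=C1[C@@H](O)CC[C@H](CO)CCC2=C(C)[C@@H]3[C@H]1CC[C@]3(C)[C@@H](O[Si](C)(C)C(C)(C)C)[C@@H]2O[Si](C)(C)C(C)(C)C | intermediate
31 | diacetate bis-TBS ether | C=C1[C@@H](OC(C)=O)CC[C@H](COC(C)=O)CCC2=C(C)[C@@H]3[C@H]1CC[C@]3(C)[C@@H](O[Si](C)(C)C(C)(C)C)[C@@H]2O[Si](C)(C)C(C)(C)C | intermediate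
32 | CNP0193272.1 ((6′S)-acetoxy, (3′R)-acetoxymethyl, 4β,5α-diol, H1 and H7a β) | C=C1[C@@H](OC(C)=O)CC[C@H](COC(C)=O)CCC2=C(C)[C@@H]3[C@H]1CC[C@]3(C)[C@@H](O)[C@@H]2O | target

## Step count, longest linear sequence, risks and fallbacks

Total: 23 steps. Longest linear sequence: 21 steps (steps 1–8 and 11–23); the chain branch (steps 9–10) joins at step 11.

**Step 19 (key step).** The macrocyclization may deliver the endo regiochemistry (twelve-membered (E)-alkene), poor facial selectivity at C6′, or oligomers and hydrosilylation products instead of ring closure. The fallback sets out from 25 and replaces the catalytic reductive coupling by a Nozaki–Hiyama–Kishi ring closure, which is regiochemically fixed by the halide position. Haloboration of the alkyne with B-iodo-9-BBN followed by protonolysis with acetic acid should give the 2-iodoalkene F1. HF·pyridine should then free the primary alcohol F2, and Dess–Martin oxidation should give the iodo aldehyde F3. CrCl2 with catalytic NiCl2 in DMSO/THF at high dilution should close ring C to the macrocyclic allylic alcohol F4; a chiral sulfonamide ligand on chromium would offer reagent control at C6′. DDQ removal of the PMB group from F4 brings the route back at 30.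

**Step 11.** Oxidative addition at the hindered tetrasubstituted enol triflate may be slow, and zerovalent palladium may ionize the vinyl epoxide of the product to a π-allyl species. The fallback sets out from 17 and 12 and uses an iron-catalysed alkyl Grignard–enol triflate coupling, which involves no zerovalent palladium. Hydroboration–oxidation of 17 (9-BBN; NaOH, H2O2) should give the primary alcohol F5, Appel bromination (CBr4, PPh3) the bromide F6, and magnesium in THF the Grignard reagent F7. Coupling of F7 with 12 under Fe(acac)3 catalysis in THF/NMP at −30 °C should give 19, where the route is rejoined.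

**Step 16.** The concave-face aldehyde may epimerize at C1 under the basic reagent before it is homologated, which would place the alkyne on the convex face. The fallback sets out from 24 and uses the Corey–Fuchs sequence, whose first stage is non-basic. CBr4, PPh3 and zinc dust in CH2Cl2 at 0 °C should give the dibromoalkene F8. Treatment with n-BuLi (2.2 equiv) in THF at −78 °C and a proton quench should then give 25, where the route is rejoined.

Further compounds
F1 | step 19 | 2-iodoalkene from 25 (C1 carries C(I)=CH2; primary TBS ether) | CC(C)(C)[Si](C)(C)OCCC[C@H](COCc1ccc(OC)cc1)CCC2=C(C)[C@@H]3[C@H](C(I)=C)CC[C@]3(C)[C@@H](O[Si](C)(C)C(C)(C)C)[C@@H]2O[Si](C)(C)C(C)(C)C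
F2 | step 19 | primary alcohol of the 2-iodoalkene | OCCC[C@H](COCc1ccc(OC)cc1)CCC2=C(C)[C@@H]3[C@H](C(I)=C)CC[C@]3(C)[C@@H](O[Si](C)(C)C(C)(C)C)[C@@H]2O[Si](C)(C)C(C)(C)C
F3 | step 19 | iodo aldehyde | O=CCC[C@H](COCc1ccc(OC)cc1)CCC2=C(C)[C@@H]3[C@H](C(I)=C)CC[C@]3(C)[C@@H](O[Si](C)(C)C(C)(C)C)[C@@H]2O[Si](C)(C)C(C)(C)C
F4 | step 19 | macrocyclic allylic alcohol ((6′S)-OH; PMB ether; bis-TBS) | C=C1[C@@H](O)CC[C@H](COCc4ccc(OC)cc4)CCC2=C(C)[C@@H]3[C@H]1CC[C@]3(C)[C@@H](O[Si](C)(C)C(C)(C)C)[C@@H]2O[Si](C)(C)C(C)(C)C
F5 | step 11 | (S)-6-(tert-butyldimethylsilyloxy)-3-[(4-methoxybenzyloxy)methyl]hexan-1-ol | CC(C)(C)[Si](C)(C)OCCC[C@H](COCc1ccc(OC)cc1)CCO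
F6 | step 11 | (S)-bromide from F5 | CC(C)(C)[Si](C)(C)OCCC[C@H](COCc1ccc(OC)cc1)CCBr
F7 | step 11 | Grignard reagent from F6 | CC(C)(C)[Si](C)(C)OCCC[C@H](COCc1ccc(OC)cc1)CC[Mg]Br
F8 | step 16 | 1α-(2,2-dibromovinyl) compound | CC(C)(C)[Si](C)(C)OCCC[C@H](COCc1ccc(OC)cc1)CCC2=C(C)[C@@H]3[C@H](C=C(Br)Br)CC[C@]3(C)[C@@H](O[Si](C)(C)C(C)(C)C)[C@@H]2O[Si](C)(C)C(C)(C)C
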